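## Plan

1. The keto acid of ring A is first closed, on paper, to its enol lactone, a (Z)-3-butylidenephthalide. Hydroxide breaks the acyl C1–O bond again in the last step. The B4 oxygen carries a tert-butyl group until then.
2. Ring B has O-aryl at B1, OH at B2, H at B3, OH at B4, H at B5 and pentyl at B6, and it is cut at B5–B6, B2–B3, B4–B5 and B1–B2. The meta oxygens B2/B4 with an unsubstituted B3 between them correspond to a ketene carbonyl carbon joined to an H–C≡C–O unit. The neighbours B1 (aryloxy) and B6 (pentyl) are the two carbons of a vinyl group.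
3. These cuts lead to a β-aryloxy-α-pentyl α'-diazo enone and tert-butoxyacetylene. The diazo group comes from a methyl ketone by diazo transfer. The O–B1 bond comes from vinylic addition–elimination of the ring A phenol on the enol tosylate of 2-acetylheptanal (heptanal plus acetyl chloride).
4. The ring A phenol comes from 2,4-dimethoxybenzoic acid, cut at the aryl–C(=O)Bu bond (directed ortho-metalation, Weinreb acylation) and at the C7 O–CH3 bond.
5. In the forward direction the ring A arene is bought and the lactone ring closes first. The ether oxygen is then attached to an open chain, and ring B closes last. Finally the tert-butyl group leaves and the lactone ring is opened.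
6. The target has no stereocentre. The Z-butylidene and E-enol-ether geometries of the intermediates are the thermodynamic ones, and both alkenes are gone in the target.

Key step: step 13

Remark on the chemistry: the target is treated as the open keto acid that is drawn. In solution it can equilibrate with its cyclic 3-hydroxyphthalide (pseudo-acid) tautomer, which is the same compound.

## Route

Step 1
Reactants: 1 pentanoyl chloride
Product: 2 N-methoxy-N-methylpentanamide
Conditions: MeONHMe·HCl, Et3N (2.2 equiv), CH2Cl2, 0 °C to rt
Reagents that add atoms: N,O-dimethylhydroxylamine hydrochloride, CNOC.Cl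
Why: N-acylation by an acid chloride is the standard entry to a Weinreb amide, which later stops the aryllithium addition at the ketone stage.

Step 2
Reactants: 3 2,4-dimethoxybenzoic acid
Product: 5 N,N-diethyl-2,4-dimethoxybenzamide, via acid chloride 4 (not isolated)
Conditions: SOCl2, toluene, 70 °C; evaporate; Et2NH (2.5 equiv), CH2Cl2, 0 °C
Reagents that add atoms: diethylamine, CCNCC
Why: Amide formation through the acid chloride installs the tertiary amide, the strongest ortho-directing group on this ring.

Step 3
Reactants: 5 N,N-diethyl-2,4-dimethoxybenzamide; 2 N-methoxy-N-methylpentanamide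
Product: 7 N,N-diethyl-2,4-dimethoxy-6-pentanoylbenzamide, via aryllithium 6 (not isolated)
Conditions: s-BuLi, TMEDA, THF, −78 °C; then 2, −78 to 0 °C; 1 M HCl
Reagents that add atoms: none
Why: In this directed ortho-metalation the amide-bound base removes H6 under kinetic control rather than H3 between the methoxy groups, and the Weinreb ketone synthesis holds the adduct as a chelate until the quench, so that only the ketone should form.

Step 4
Reactants: 7 N,N-diethyl-2,4-dimethoxy-6-pentanoylbenzamide
Product: 9 (Z)-3-butylidene-5,7-dimethoxyisobenzofuran-1(3H)-one, via lactol 8 (not isolated)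
Conditions: TsOH·H2O (1.5 equiv), toluene, reflux, then Dean–Stark
Reagents that add atoms: none
Why: The neighbouring ketone oxygen attacks the protonated amide, as in the acid lactonisation of ortho-functionalised tertiary benzamides to phthalides, and acid-catalysed dehydration of the pseudo-acid under equilibrating conditions should give the more stable Z alkene, whose propyl chain points away from H4.

Step 5
Reactants: 9 (Z)-3-butylidene-5,7-dimethoxyisobenzofuran-1(3H)-one
Product: 10 (Z)-3-butylidene-7-hydroxy-5-methoxyisobenzofuran-1(3H)-one
Conditions: BCl3 (1.2 equiv), CH2Cl2, −78 to 0 °C; H2O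
Reagents that add atoms: none
Why: In this chelation-controlled aryl methyl ether cleavage BCl3 bridges the lactone carbonyl and the peri C7 methoxy oxygen, so only that methyl group is lost and the C5 methoxy group stays.

Step 6
Reactants: 11 heptanal
Product: 12 (E)-4-(hept-1-en-1-yl)morpholine
Conditions: morpholine (1.2 equiv), toluene, Dean–Stark, reflux; distil
Reagents that add atoms: morpholine, C1COCCN1
Why: Enamine formation from an aldehyde and a secondary amine with azeotropic removal of water should give the less strained E enamine.

Step 7
Reactants: 12 (E)-4-(hept-1-en-1-yl)morpholine; 13 acetyl chloride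
Product: 15 2-acetylheptanal (chelated enol form (Z)-3-(hydroxymethylene)octan-2-one), via acyl enamine 14 (not isolated)
Conditions: Et3N, CH2Cl2, 0 °C to rt; then 2 M HCl, rt
Reagents that add atoms: water, O
Why: The Stork enamine acylation places the acetyl group on the former α-carbon of heptanal without regiochemical ambiguity, and acid hydrolysis of the vinylogous amide releases the β-keto aldehyde.

Step 8
Reactants: 15 2-acetylheptanal
Product: 16 (E)-3-(tosyloxymethylene)octan-2-one
Conditions: TsCl, Et3N, DMAP (cat.), CH2Cl2, 0 °C
Reagents that add atoms: 4-toluenesulfonyl chloride, Cc1ccc(cc1)S(=O)(=O)Cl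
Why: O-sulfonylation of a hydroxymethylene ketone takes place at the less hindered, aldehyde-derived oxygen and gives the enol tosylate with the sulfonate trans to the acetyl group; any Z isomer converges in the next step.

Step 9
Reactants: 10 (Z)-3-butylidene-7-hydroxy-5-methoxyisobenzofuran-1(3H)-one; 16 (E)-3-(tosyloxymethylene)octan-2-one
Product: 17 (E)-3-({[(Z)-3-butylidene-5-methoxy-1-oxo-1,3-dihydroisobenzofuran-7-yl]oxy}methylene)octan-2-one
Conditions: K2CO3, DMF, 0 °C to rt
Reagents that add atoms: none
Why: In this vinylic substitution by addition–elimination the phenoxide adds to the β-carbon of the activated enone and tosylate leaves, the reagent being attacked at carbon like a vinylogous carboxylic–sulfonic anhydride, and the rotatable enolate intermediate lets the product settle in the E geometry.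

Step 10
Reactants: 17 the aryloxymethylene methyl ketone
Product: 20 (E)-1-diazo-3-({[(Z)-3-butylidene-5-methoxy-1-oxo-1,3-dihydroisobenzofuran-7-yl]oxy}methylene)octan-2-one, via lithium enolate 18 (not isolated), via trifluoroacetyl diketone 19 (not isolated)
Conditions: LiN(SiMe3)2, THF, −78 °C; CF3CO2CH2CF3, −78 °C; 5% HCl wash; then MsN3, Et3N, H2O (1 equiv), MeCN, rt
Reagents that add atoms: methanesulfonyl azide, CS(=O)(=O)N=[N+]=[N-]
Why: Detrifluoroacetylative diazo transfer (kinetic deprotonation of the only acidic site, Claisen trifluoroacetylation, azide transfer with loss of the activating group) is the established route to α,β-unsaturated diazomethyl ketones and avoids diazomethane, which can add as a dipole to the C=C bond of enoyl chlorides.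

Step 11
Reactants: 21 trichloroethylene; 22 potassium tert-butoxide
Product: 24 (E)-1,2-dichlorovinyl tert-butyl ether, via dichloroacetylene 23 (not isolated)
Conditions: THF, −60 °C to rt, argon; distil under reduced pressure
Reagents that add atoms: none
Why: Base-induced dehydrochlorination followed by anti addition of tert-butanol to the hazardous chloroalkyne, which stays in solution, is the standard preparation of 1,2-dichlorovinyl ethers and sets the E geometry.

Step 12
Reactants: 24 (E)-1,2-dichlorovinyl tert-butyl ether
Product: 27 tert-butoxyacetylene, via chloroalkyne 25 (not isolated), via lithium acetylide 26 (not isolated)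
Conditions: n-BuLi (2.2 equiv), Et2O, −78 to −40 °C; H2O, −78 °C; trap-to-trap distillation, kept cold
Reagents that add atoms: none
Why: Elimination of HCl, chlorine–lithium exchange and protonation form the known sequence to alkoxyacetylenes, and a tert-alkyl ynol ether is chosen because it is a distillable known compound removable by acid, whereas a silyl ynol ether with hydrogen on the other alkyne carbon would need the impractical unsubstituted ynolate.

Step 13
Reactants: 20 the α'-diazo enone; 27 tert-butoxyacetylene
Product: 32 (Z)-3-butylidene-7-(4-tert-butoxy-2-hydroxy-6-pentylphenoxy)-5-methoxyisobenzofuran-1(3H)-one, via vinylketene 28 (not isolated), via vinylcyclobutenone 29 (not isolated), via dienylketene 30 (not isolated), via cyclohexadienone 31 (not isolated)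
Conditions: 27 (4 equiv), degassed CH2Cl2, hν (254 nm, quartz), 10–15 °C; evaporate; toluene, 80–110 °C
Reagents that add atoms: none
Why: Light expels N2 from 20 and the alkenyl group shifts to the carbene carbon (photo-Wolff rearrangement, B5–B6 bond) to give vinylketene 28, whose carbonyl carbon is attacked by the electron-rich CH terminus of 27 in a regiospecific [2+2] cycloaddition (B2–B3 and B4–B5 bonds) that leads to 4-alkenylcyclobutenone 29. On warming, 29 opens in a reversible conrotatory 4π electrocyclic reaction to dienylketene 30, and because only the isomer with the alkenyl group turned inward can react further, the equilibrium drains through it. Ring B closes by a disrotatory 6π electrocyclisation of 30 between the ketene carbon and the aryloxy-bearing alkene terminus (B2–B1 bond), and dienone 31 enolises irreversibly to the phenol. This is the diazo ketone form of the Danheiser benzannulation, established for α,β-unsaturated α'-diazo ketones with oxygen-substituted alkynes. No stereocentre survives, since the sp3 carbons of 29 and 31 are lost on aromatisation; the selectivity needed is the orientation of the alkyne, and the oxygen-polarised triple bond secures it, placing the new hydroxyl at B2 beside the aryloxy carbon and the tert-butoxy group at B4 with hydrogen at B3 between them. The E enol ether keeps the aryloxy group on the outside of the closing triene, the enol lactone shields the pentanoyl ketone from photochemical γ-hydrogen abstraction, and evaporating the excess 27 before heating prevents its retro-ene breakdown to ketene.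

Step 14
Reactants: 32 the tert-butyl ether
Product: 33 (Z)-3-butylidene-7-(2,4-dihydroxy-6-pentylphenoxy)-5-methoxyisobenzofuran-1(3H)-one
Conditions: TFA–CH2Cl2 (1:4), 0 °C to rt
Reagents that add atoms: none
Why: Acidolysis of an aryl tert-butyl ether releases the phenol and isobutene, every free position on both rings is flanked by two substituents so that recapture of the tert-butyl cation is sterically disfavoured, and the enol lactone, methyl ether and diaryl ether are inert to anhydrous TFA.

Step 15
Reactants: 33 the resorcinol enol lactone
Product: 35 2-(2,4-dihydroxy-6-pentylphenoxy)-4-methoxy-6-pentanoylbenzoic acid (target), via tripotassium salt 34 (not isolated)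
Conditions: KOH (5 equiv), THF–H2O, rt, argon; then 1 M HCl, 0 °C, pH 2
Reagents that add atoms: potassium hydroxide, [K+].[OH-]
Why: In this enol ester saponification hydroxide attacks the lactone carbonyl and the departing enolate becomes the pentanoyl ketone, which makes the opening irreversible, while exclusion of air protects the electron-rich ring B and any E alkene isomer or acyl shift onto the B2 oxygen converges on the same salt.

## Compound list

1 | pentanoyl chloride | CCCCC(=O)Cl | starting material
2 | N-methoxy-N-methylpentanamide | CCCCC(=O)N(C)OC | intermediate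
3 | 2,4-dimethoxybenzoic acid | COc1ccc(C(=O)O)c(OC)c1 | starting material
4 | 2,4-dimethoxybenzoyl chloride (not isolated) | COc1ccc(C(=O)Cl)c(OC)c1 | intermediate
5 | N,N-diethyl-2,4-dimethoxybenzamide | CCN(CC)C(=O)c1ccc(OC)cc1OC | intermediate
6 | N,N-diethyl-6-lithio-2,4-dimethoxybenzamide (not isolated) | CCN(CC)C(=O)c1c([Li])cc(OC)cc1OC | intermediate
7 | N,N-diethyl-2,4-dimethoxy-6-pentanoylbenzamide | CCCCC(=O)c1cc(OC)cc(OC)c1C(=O)N(CC)CC | intermediate
8 | 3-butyl-3-hydroxy-5,7-dimethoxyisobenzofuran-1(3H)-one (racemic, not isolated) | CCCCC1(O)OC(=O)c2c(OC)cc(OC)cc21 | intermediate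
9 | (Z)-3-butylidene-5,7-dimethoxyisobenzofuran-1(3H)-one | COc1cc(OC)cc2c1C(=O)O/C2=C\CCC | intermediate
10 | (Z)-3-butylidene-7-hydroxy-5-methoxyisobenzofuran-1(3H)-one | Oc1cc(OC)cc2c1C(=O)O/C2=C\CCC | intermediate
11 | heptanal | CCCCCCC=O | starting material
12 | (E)-4-(hept-1-en-1-yl)morpholine | CCCCC/C=C/N1CCOCC1 | intermediate
13 | acetyl chloride | CC(=O)Cl | starting material
14 | (E)-3-(morpholinomethylene)octan-2-one (not isolated) | CC(=O)/C(CCCCC)=C/N1CCOCC1 | intermediate
15 | 2-acetylheptanal, drawn as (Z)-3-(hydroxymethylene)octan-2-one | CC(=O)/C(CCCCC)=C\O | intermediate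
16 | (E)-3-(tosyloxymethylene)octan-2-one | CC(=O)/C(CCCCC)=C/OS(=O)(=O)c1ccc(C)cc1 | intermediate
17 | (E)-3-({[(Z)-3-butylidene-5-methoxy-1-oxo-1,3-dihydroisobenzofuran-7-yl]oxy}methylene)octan-2-one | CC(=O)/C(CCCCC)=C/Oc1cc(OC)cc2c1C(=O)O/C2=C\CCC | intermediate
18 | lithium enolate of 17 at the methyl group (not isolated) | [Li+].C=C([O-])/C(CCCCC)=C/Oc1cc(OC)cc2c1C(=O)O/C2=C\CCC | intermediate
19 | 1-trifluoroacetyl derivative of 17, a 1,3-diketone (not isolated) | O=C(CC(=O)/C(CCCCC)=C/Oc1cc(OC)cc2c1C(=O)O/C2=C\CCC)C(F)(F)F | intermediate
20 | (E)-1-diazo-3-({[(Z)-3-butylidene-5-methoxy-1-oxo-1,3-dihydroisobenzofuran-7-yl]oxy}methylene)octan-2-one | [N-]=[N+]=CC(=O)/C(CCCCC)=C/Oc1cc(OC)cc2c1C(=O)O/C2=C\CCC | intermediate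
21 | trichloroethylene | ClC=C(Cl)Cl | starting material
22 | potassium tert-butoxide | CC(C)(C)[O-].[K+] | starting material
23 | dichloroacetylene (not isolated) | ClC#CCl | intermediate
24 | (E)-1,2-dichlorovinyl tert-butyl ether | Cl/C=C(/Cl)OC(C)(C)C | intermediate
25 | 1-tert-butoxy-2-chloroacetylene (not isolated) | ClC#COC(C)(C)C | intermediate
26 | lithium tert-butoxyacetylide (not isolated) | [Li]C#COC(C)(C)C | intermediate
27 | tert-butoxyacetylene | C#COC(C)(C)C | intermediate
28 | (E)-4-aryloxy-3-pentylbuta-1,3-dien-1-one, aryl = ring A phthalide (vinylketene, not isolated) | O=C=C/C(CCCCC)=C/Oc1cc(OC)cc2c1C(=O)O/C2=C\CCC | intermediate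
29 | 3-tert-butoxy-4-[(E)-1-aryloxyhept-1-en-2-yl]cyclobut-2-en-1-one (racemic, not isolated) | O=C1C=C(OC(C)(C)C)C1/C(CCCCC)=C/Oc1cc(OC)cc2c1C(=O)O/C2=C\CCC | intermediate
30 | (3E,5E)-6-aryloxy-3-tert-butoxy-5-pentylhexa-1,3,5-trien-1-one (dienylketene, not isolated) | O=C=C/C(OC(C)(C)C)=C\C(CCCCC)=C\Oc1cc(OC)cc2c1C(=O)O/C2=C\CCC | intermediate
31 | 6-aryloxy-3-tert-butoxy-5-pentylcyclohexa-2,4-dien-1-one (racemic, not isolated) | O=C1C=C(OC(C)(C)C)C=C(CCCCC)C1Oc1cc(OC)cc2c1C(=O)O/C2=C\CCC | intermediate
32 | (Z)-3-butylidene-7-(4-tert-butoxy-2-hydroxy-6-pentylphenoxy)-5-methoxyisobenzofuran-1(3H)-one | CCCCCc1cc(OC(C)(C)C)cc(O)c1Oc1cc(OC)cc2c1C(=O)O/C2=C\CCC | intermediate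
33 | (Z)-3-butylidene-7-(2,4-dihydroxy-6-pentylphenoxy)-5-methoxyisobenzofuran-1(3H)-one | CCCCCc1cc(O)cc(O)c1Oc1cc(OC)cc2c1C(=O)O/C2=C\CCC | intermediate
34 | tripotassium salt of the target (not isolated) | CCCCCc1cc([O-])cc([O-])c1Oc1cc(OC)cc(C(=O)CCCC)c1C(=O)[O-].[K+].[K+].[K+] | intermediate
35 | 2-(2,4-dihydroxy-6-pentylphenoxy)-4-methoxy-6-pentanoylbenzoic acid | CCCCCc1cc(O)cc(O)c1Oc1cc(OC)cc(C(=O)CCCC)c1C(=O)O | target

## Step count

Total step count: 15.
Longest linear sequence: 9 steps from 2,4-dimethoxybenzoic acid (steps 2, 3, 4, 5, 9, 10, 13, 14, 15).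

## Steps most likely to fail

**Step 13.** The butylidenephthalide chromophore competes for the light. Loss of nitrogen may therefore be slow while the exocyclic alkene isomerises or dimerises. The carbene may be reached in its triplet state and abstract hydrogen instead of rearranging. The phenol being formed may also intercept the ketene.

The fallback sets out from 10 and comes back at 33; ring B is bought instead of built. Olivetol is benzylated (BnBr, K2CO3, DMF) to 1,3-bis(benzyloxy)-5-pentylbenzene F1. This is iodinated next to the pentyl group and para to an ether oxygen (NIS, MeCN) to give 1,5-bis(benzyloxy)-2-iodo-3-pentylbenzene F2. Oxidation in the presence of 1,3,5-trimethoxybenzene (mCPBA, TsOH·H2O, MeCN) gives [2,4-bis(benzyloxy)-6-pentylphenyl](2,4,6-trimethoxyphenyl)iodonium tosylate F3. Metal-free O-arylation of 10 with this salt (K2CO3, toluene, 50 °C) tolerates two ortho substituents on the transferred ring. It should give (Z)-7-[2,4-bis(benzyloxy)-6-pentylphenoxy]-3-butylidene-5-methoxyisobenzofuran-1(3H)-one F4. BCl3 with pentamethylbenzene at −78 °C then removes both benzyl groups without touching the butylidene alkene and gives 33.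

**Step 10.** The amide base or the liberated trifluoroethoxide may open the enol lactone. Conjugate addition–elimination at the aryloxy enone may also expel the phenoxide before the methyl group is deprotonated.

The fallback sets out from 17 and comes back at 20 without any strong base. Soft enolisation (TMSOTf, Et3N, CH2Cl2, 0 °C) gives the 2-(trimethylsilyloxy)diene F5. NBS in THF at −78 °C brominates its CH2 terminus to give the bromomethyl ketone F6. N,N'-ditosylhydrazine with DBU in THF at 0 °C converts the bromomethyl ketone into diazo ketone 20 by substitution and double sulfinate loss.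

**Step 9.** The hydrogen-bonded, hindered phenoxide may react sluggishly. It may take up the sulfonyl group by attack at sulfur instead of at the vinyl carbon. The enol tosylate may also decompose under the basic conditions.

The fallback sets out from 10 and comes back at 17; it forms the C–O bond first and introduces the pentyl group afterwards. DABCO-catalysed oxa-Michael addition of 10 to but-3-yn-2-one (CH2Cl2, 0 °C) gives the (E)-4-aryloxybut-3-en-2-one F7. Electrophilic α-iodination of this vinylogous ester (NIS, CH2Cl2, 0 °C) gives the (Z)-4-aryloxy-3-iodobut-3-en-2-one F8. Negishi coupling with C5H11ZnBr and PdCl2(dppf) in THF at rt replaces iodine by pentyl with retention of geometry and gives 17.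

## Further compounds

F1 | step 13 | 1,3-bis(benzyloxy)-5-pentylbenzene | CCCCCc1cc(OCc2ccccc2)cc(OCc2ccccc2)c1
F2 | step 13 | 1,5-bis(benzyloxy)-2-iodo-3-pentylbenzene | CCCCCc1cc(OCc2ccccc2)cc(OCc2ccccc2)c1I
F3 | step 13 | [2,4-bis(benzyloxy)-6-pentylphenyl](2,4,6-trimethoxyphenyl)iodonium tosylate | CCCCCc1cc(OCc2ccccc2)cc(OCc2ccccc2)c1[I+]c1c(OC)cc(OC)cc1OC.Cc1ccc(cc1)S(=O)(=O)[O-]
F4 | step 13 | (Z)-7-[2,4-bis(benzyloxy)-6-pentylphenoxy]-3-butylidene-5-methoxyisobenzofuran-1(3H)-one | CCCCCc1cc(OCc2ccccc2)cc(OCc2ccccc2)c1Oc1cc(OC)cc2c1C(=O)O/C2=C\CCC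
F5 | step 10 | 2-(trimethylsilyloxy)diene from 17 | C=C(O[Si](C)(C)C)/C(CCCCC)=C/Oc1cc(OC)cc2c1C(=O)O/C2=C\CCC
F6 | step 10 | (E)-1-bromo-3-(aryloxymethylene)octan-2-one, aryl = ring A phthalide | BrCC(=O)/C(CCCCC)=C/Oc1cc(OC)cc2c1C(=O)O/C2=C\CCC
F7 | step 9 | (E)-4-aryloxybut-3-en-2-one, aryl = ring A phthalide | CC(=O)/C=C/Oc1cc(OC)cc2c1C(=O)O/C2=C\CCC
F8 | step 9 | (Z)-4-aryloxy-3-iodobut-3-en-2-one, aryl = ring A phthalide | CC(=O)/C(I)=C/Oc1cc(OC)cc2c1C(=O)O/C2=C\CCC
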